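## Retrosynthetic overview

1. Target 26 ⇐ (C9 esterification, desilylation, C11 methylenation) trans-fused lactone 20 ⇐ (C8 reduction, lactonisation) oxygen-bridged ketone 18.
2. Ring B of 18 is opened at C5–C6. The strategy rests on C5 being the only hydrogen-bearing carbon next to the ring A oxygen (C10 is quaternary), so ring A is carried with a bare C5H2 and the C5–C6 bond is made from that C–H bond by hydrogen-atom transfer and 7-endo radical addition to the C6=C7–C8=O enone of 16.
3. Enone 16 ⇐ Mannich methylenation of γ-keto ester 13 ⇐ Negishi acylation of the α-silyloxy acid 9 (C8) with the zinc homoenolate of methyl propanoate (C7, C11, C12).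
4. Acid 9 ⇐ oxepane diol 6 ⇐ 7-exo opening of Sharpless epoxide 5 by the C5 hydroxyl (sets C9 and C10) ⇐ diol 4 ⇐ Ru–BINAP hydrogenation (sets C4) ⇐ geranyl acetate 1, which supplies C1–C5, C8–C10 and both methyl groups.
5. Order of ring formation: ring A (step 4), ring B (step 10), lactone (step 12).

Key step: step 10

Numbering used below: C10 is the methyl-bearing quaternary ether carbon, C1–C3 the ring A methylenes, C4 the methyl-bearing methine, C5 the second ether carbon, C6–C9 the ring B carbons (C7 carries C11, C8 the lactone oxygen, C9 the ester oxygen), C12 the lactone carbonyl and C13 the exocyclic methylene. Ring A is O/C5/C4/C3/C2/C1/C10; ring B is O/C5/C6/C7/C8/C9/C10. The target is 4S,5R,7R,8R,9S,10R.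

Assumption: the Ru–BINAP hydrogenation of the 2-methyl allylic alcohol in step 2 follows the enantioface preference established for geraniol; the choice of the (S)-ligand rests on this.

## Route

Step 1
Reactants: 1 geranyl acetate
Product: 2 (2E,6E)-8-hydroxy-3,7-dimethylocta-2,6-dien-1-yl acetate
Conditions: SeO2 (0.2 equiv), t-BuOOH (3 equiv), salicylic acid (0.1 equiv), CH2Cl2, 23 °C
Reagents that add atoms: tert-butyl hydroperoxide CC(C)(C)OO (oxygen passed on through catalytic selenium dioxide O=[Se]=O)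
Why: SeO2-catalysed allylic hydroxylation (ene reaction then [2,3]-sigmatropic shift) is selective for the (E)-methyl group of the electron-rich trisubstituted C6=C7 alkene, while the acetate-deactivated C2=C3 alkene is left alone; no stereocentre is formed.

Step 2
Reactants: 2 (2E,6E)-8-hydroxy-3,7-dimethylocta-2,6-dien-1-yl acetate
Product: 4 (2E,7S)-3,7-dimethyloct-2-ene-1,8-diol, via hydroxy acetate 3 (not isolated)
Conditions: H2 (50 atm), Ru(OAc)2[(S)-BINAP] (1 mol%), MeOH, 25 °C; then K2CO3 (0.2 equiv), 25 °C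
Reagents that add atoms: none
Why: Noyori asymmetric hydrogenation with the Ru–BINAP dicarboxylate needs a coordinating free hydroxyl, so only the allylic alcohol alkene is reduced and the allylic acetate alkene survives; by the geraniol enantioface model the (S)-ligand should give the 7S centre (C4 of the target), and base-catalysed transesterification in the same methanol then frees the allylic alcohol for step 3.

Step 3
Reactants: 4 (2E,7S)-3,7-dimethyloct-2-ene-1,8-diol
Product: 5 [(2S,3S)-3-[(4S)-5-hydroxy-4-methylpentyl]-3-methyloxiran-2-yl]methanol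
Conditions: Ti(Oi-Pr)4 (0.2 equiv), L-(+)-diethyl tartrate (0.24 equiv), t-BuOOH (2 equiv), 4 Å MS, CH2Cl2, −20 °C
Reagents that add atoms: tert-butyl hydroperoxide CC(C)(C)OO
Why: Katsuki–Sharpless asymmetric epoxidation of the (E)-allylic alcohol with the L-(+)-tartrate ligand should give the (2S,3S)-epoxide by reagent control, as for geraniol, which fixes C9 and sets C10 in the sense that step 4 inverts; the remote saturated primary alcohol is not oxidised.

Step 4
Reactants: 5 [(2S,3S)-3-[(4S)-5-hydroxy-4-methylpentyl]-3-methyloxiran-2-yl]methanol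
Product: 6 (1S)-1-[(2R,6S)-2,6-dimethyloxepan-2-yl]ethane-1,2-diol
Conditions: camphorsulfonic acid (0.1 equiv), CH2Cl2 (0.01 M), 0 to 23 °C
Reagents that add atoms: none
Why: acid-catalysed intramolecular epoxide opening (7-exo-tet hydroxy epoxide cyclisation) by the C5 hydroxyl at the tertiary carbon C10 closes ring A with inversion at C10 (10R) and leaves C9 untouched; the 8-endo path to C9 is disfavoured by ring size and by the inductive effect of the C8 hydroxymethyl group, and high dilution suppresses intermolecular opening.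

Step 5
Reactants: 6 (1S)-1-[(2R,6S)-2,6-dimethyloxepan-2-yl]ethane-1,2-diol
Product: 7 (2R,6S)-2-[(1S)-1,2-bis[(tert-butyldimethylsilyl)oxy]ethyl]-2,6-dimethyloxepane
Conditions: t-BuMe2SiOTf (2.5 equiv), 2,6-lutidine (4 equiv), CH2Cl2, −78 to 0 °C
Reagents that add atoms: tert-butyldimethylsilyl trifluoromethanesulfonate CC(C)(C)[Si](C)(C)OS(=O)(=O)C(F)(F)F
Why: silylation with the silyl triflate and a hindered pyridine base covers both hydroxyls, including the neopentylic secondary one at C9 that the silyl chloride would not reach.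

Step 6
Reactants: 7 (2R,6S)-2-[(1S)-1,2-bis[(tert-butyldimethylsilyl)oxy]ethyl]-2,6-dimethyloxepane
Product: 8 (2S)-2-[(tert-butyldimethylsilyl)oxy]-2-[(2R,6S)-2,6-dimethyloxepan-2-yl]ethan-1-ol
Conditions: HF·pyridine, pyridine, THF, 0 °C
Reagents that add atoms: none
Why: buffered HF·pyridine cleaves the unhindered primary silyl ether much faster than the secondary one flanked by the quaternary C10 (selective desilylation by steric differentiation).

Step 7
Reactants: 8 (2S)-2-[(tert-butyldimethylsilyl)oxy]-2-[(2R,6S)-2,6-dimethyloxepan-2-yl]ethan-1-ol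
Product: 9 (2R)-2-[(tert-butyldimethylsilyl)oxy]-2-[(2R,6S)-2,6-dimethyloxepan-2-yl]acetic acid
Conditions: TEMPO (0.2 equiv), PhI(OAc)2 (2.2 equiv), MeCN/H2O 1:1, 23 °C
Reagents that add atoms: water O
Why: TEMPO/PhI(OAc)2 oxidation in aqueous acetonitrile takes the primary alcohol through the aldehyde hydrate to the acid under near-neutral conditions that should neither epimerise C9 nor cleave the silyl ether.

Step 8
Reactants: 9 (2R)-2-[(tert-butyldimethylsilyl)oxy]-2-[(2R,6S)-2,6-dimethyloxepan-2-yl]acetic acid; 10 methyl 3-bromopropanoate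
Product: 13 methyl (5R)-5-[(tert-butyldimethylsilyl)oxy]-5-[(2R,6S)-2,6-dimethyloxepan-2-yl]-4-oxopentanoate, via acid chloride 11 (not isolated), via zinc reagent 12 (not isolated)
Conditions: 9, 1-chloro-N,N,2-trimethylprop-1-en-1-amine, CH2Cl2, 0 to 23 °C; separately 10, Zn dust (activated by BrCH2CH2Br and Me3SiCl), LiCl, THF, 50 °C; combine, Pd(PPh3)4 (5 mol%), THF, 0 to 23 °C
Reagents that add atoms: none
Why: the acid chloride is formed under neutral conditions with the Ghosez reagent and coupled with the ester-bearing alkylzinc bromide in a Pd-catalysed Negishi acylation, which stops at the ketone, tolerates the ester in the nucleophile (the reason for zinc in place of lithium or magnesium) and does not touch C9.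

Step 9
Reactants: 13 methyl (5R)-5-[(tert-butyldimethylsilyl)oxy]-5-[(2R,6S)-2,6-dimethyloxepan-2-yl]-4-oxopentanoate
Product: 16 methyl (5R)-5-[(tert-butyldimethylsilyl)oxy]-5-[(2R,6S)-2,6-dimethyloxepan-2-yl]-3-methylidene-4-oxopentanoate, via Mannich base 14 (not isolated), via ammonium iodide 15 (not isolated)
Conditions: LiN(SiMe3)2 (1.1 equiv), THF, −78 °C; [CH2=NMe2]I, −78 to 0 °C; MeI, CH2Cl2, 23 °C; NaHCO3 (aq.), CH2Cl2, 23 °C
Reagents that add atoms: N,N-dimethylmethyleneiminium iodide (Eschenmoser's salt) C=[N+](C)C.[I-]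
Why: kinetic deprotonation takes the C7 methylene (ketone α-CH2, more acidic than the ester α-CH2 and far more accessible than the C9 methine), the enolate undergoes a Mannich reaction with Eschenmoser's salt, and quaternisation followed by mild E1cB elimination gives the α-methylene ketone without a base strong enough to move the alkene into conjugation with the ester.

Step 10
Reactants: 16 methyl (5R)-5-[(tert-butyldimethylsilyl)oxy]-5-[(2R,6S)-2,6-dimethyloxepan-2-yl]-3-methylidene-4-oxopentanoate
Product: 17 methyl 2-[(1R,2R,4RS,6R,7S)-2-[(tert-butyldimethylsilyl)oxy]-1,7-dimethyl-3-oxo-11-oxabicyclo[4.4.1]undecan-4-yl]acetate (both C7 epimers; C7 is locant 4 of the bicycle)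
Conditions: (Bu4N)4[W10O32] (5 mol%), MeCN (0.01 M, degassed), 390 nm LED, 23 °C, Ar
Reagents that add atoms: none
Why: Proposed new method: photoexcited decatungstate is an electrophilic hydrogen abstractor and should take the hydridic, unhindered C5–H next to the ring A oxygen in preference to C9–H, which is deactivated by the adjacent carbonyl and buried between the quaternary C10 and the silyl ether; the nucleophilic α-alkoxy radical then adds to the unsubstituted terminus C6 of the enone in a 7-endo-trig closure of ring B, and the α-keto radical at C7 is reduced by the reduced polyoxometalate (back hydrogen transfer, or electron transfer then protonation), which closes the catalytic cycle. The closest known reaction type is the intermolecular decatungstate-photocatalysed α-C–H alkylation of cyclic ethers with electron-poor alkenes (photocatalytic Giese reaction); its use for an intramolecular, ring-bridging closure is the untested element. At C5 the four-atom tether from C10 can only reach the face of ring A cis to the C10 arm, so the bridge dictates the 5R configuration. C7 is created in the hydrogen-return step without control and is corrected in step 11. The step needs C5–H abstraction over all other C–H bonds (secured by polarity and accessibility; abstraction elsewhere is reversible and unproductive), 7-endo over 6-exo closure (secured by polarity-matched attack at the terminal β-carbon, the 6-exo mode would hit the substituted α-carbon) and cyclisation over oligomerisation (secured by 0.01 M dilution and by the quaternary C10, which holds the acceptor next to C5). The 390 nm light is absorbed by the catalyst and not by the enone.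

Step 11
Reactants: 17 methyl 2-[(1R,2R,4RS,6R,7S)-2-[(tert-butyldimethylsilyl)oxy]-1,7-dimethyl-3-oxo-11-oxabicyclo[4.4.1]undecan-4-yl]acetate
Product: 18 methyl 2-[(1R,2R,4R,6R,7S)-2-[(tert-butyldimethylsilyl)oxy]-1,7-dimethyl-3-oxo-11-oxabicyclo[4.4.1]undecan-4-yl]acetate
Conditions: DBU (0.2 equiv), PhMe, 23 °C
Reagents that add atoms: none
Why: catalytic amidine base epimerises C7 through the C7 enolate (thermodynamic equilibration) and should favour the 7R epimer whose acetate arm points to the exo face of ring B, away from the C1–C4 bridge; the C9 methine, shielded by C10 and the silyl ether, enolises much more slowly and should keep its configuration.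

Step 12
Reactants: 18 methyl 2-[(1R,2R,4R,6R,7S)-2-[(tert-butyldimethylsilyl)oxy]-1,7-dimethyl-3-oxo-11-oxabicyclo[4.4.1]undecan-4-yl]acetate
Product: 20 (4S,5R,7R,8R,9S,10R)-9-[(tert-butyldimethylsilyl)oxy]-5,10-epoxygermacran-12,8-olide, via hydroxy ester 19 (not isolated)
Conditions: NaBH4, CeCl3·7H2O, MeOH/THF, −40 °C; then pyridinium p-toluenesulfonate (0.1 equiv), PhMe, 60 °C
Reagents that add atoms: none
Why: borohydride reduction under Luche-type conditions should deliver hydride to the exo face of the C8 carbonyl, the endo face being covered by the C1–C4 bridge of ring A, to give the endo 8R alcohol trans to the C7 arm (substrate control), and acid-catalysed transesterification then closes the trans-fused γ-lactone; the cerium salt keeps the medium weakly basic so that the C9 silyl group should not migrate.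

Step 13
Reactants: 20 (4S,5R,7R,8R,9S,10R)-9-[(tert-butyldimethylsilyl)oxy]-5,10-epoxygermacran-12,8-olide
Product: 23 (4S,5R,7R,8R,9S,10R)-9-[(tert-butyldimethylsilyl)oxy]-5,10-epoxygermacr-11(13)-en-12,8-olide, via Mannich base 21 (not isolated), via ammonium iodide 22 (not isolated)
Conditions: LiN(i-Pr)2 (1.2 equiv), THF, −78 °C; [CH2=NMe2]I, −78 to 23 °C; MeI, CH2Cl2/MeOH, 23 °C; NaHCO3 (aq.), CH2Cl2, 23 °C
Reagents that add atoms: N,N-dimethylmethyleneiminium iodide (Eschenmoser's salt) C=[N+](C)C.[I-]
Why: the lactone enolate undergoes a Mannich reaction with Eschenmoser's salt at C11, and quaternisation followed by Hofmann-type elimination (Mannich α-methylenation) installs the exocyclic alkene; the silyl ether covers O9 and no other acidic C–H is present.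

Step 14
Reactants: 23 (4S,5R,7R,8R,9S,10R)-9-[(tert-butyldimethylsilyl)oxy]-5,10-epoxygermacr-11(13)-en-12,8-olide
Product: 24 (4S,5R,7R,8R,9S,10R)-5,10-epoxy-9-hydroxygermacr-11(13)-en-12,8-olide
Conditions: HF (48% aq.), MeCN, 0 to 23 °C
Reagents that add atoms: none
Why: acidic fluoride cleaves the hindered silyl ether (desilylation) without the basic nucleophiles that would add to the α-methylene lactone.

Step 15
Reactants: 24 (4S,5R,7R,8R,9S,10R)-5,10-epoxy-9-hydroxygermacr-11(13)-en-12,8-olide; 25 3-methylbutanoyl chloride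
Product: 26 (4S,5R,7R,8R,9S,10R)-5,10-epoxy-9-(3-methylbutanoyloxy)germacr-11(13)-en-12,8-olide (CNP0274454.1)
Conditions: Et3N (3 equiv), DMAP (0.2 equiv), CH2Cl2, 0 to 23 °C
Reagents that add atoms: none
Why: DMAP-catalysed acylation with the acid chloride should esterify the hindered C9 alcohol with retention, the reversible conjugate addition of amine to the methylene lactone being unproductive.

## Compound list

1 | geranyl acetate, (2E)-3,7-dimethylocta-2,6-dien-1-yl acetate | CC(C)=CCC/C(C)=C/COC(C)=O | starting material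
2 | (2E,6E)-8-hydroxy-3,7-dimethylocta-2,6-dien-1-yl acetate | OC/C(C)=C/CC/C(C)=C/COC(C)=O | intermediate
3 | (2E,7S)-8-hydroxy-3,7-dimethyloct-2-en-1-yl acetate | OC[C@@H](C)CCC/C(C)=C/COC(C)=O | intermediate
4 | (2E,7S)-3,7-dimethyloct-2-ene-1,8-diol | OC[C@@H](C)CCC/C(C)=C/CO | intermediate
5 | [(2S,3S)-3-[(4S)-5-hydroxy-4-methylpentyl]-3-methyloxiran-2-yl]methanol | OC[C@@H](C)CCC[C@]1(C)O[C@H]1CO | intermediate
6 | (1S)-1-[(2R,6S)-2,6-dimethyloxepan-2-yl]ethane-1,2-diol | OC[C@H](O)[C@@]1(C)CCC[C@H](C)CO1 | intermediate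
7 | (2R,6S)-2-[(1S)-1,2-bis[(tert-butyldimethylsilyl)oxy]ethyl]-2,6-dimethyloxepane | CC(C)(C)[Si](C)(C)OC[C@H](O[Si](C)(C)C(C)(C)C)[C@@]1(C)CCC[C@H](C)CO1 | intermediate
8 | (2S)-2-[(tert-butyldimethylsilyl)oxy]-2-[(2R,6S)-2,6-dimethyloxepan-2-yl]ethan-1-ol | OC[C@H](O[Si](C)(C)C(C)(C)C)[C@@]1(C)CCC[C@H](C)CO1 | intermediate
9 | (2R)-2-[(tert-butyldimethylsilyl)oxy]-2-[(2R,6S)-2,6-dimethyloxepan-2-yl]acetic acid | OC(=O)[C@H](O[Si](C)(C)C(C)(C)C)[C@@]1(C)CCC[C@H](C)CO1 | intermediate
10 | methyl 3-bromopropanoate | COC(=O)CCBr | starting material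
11 | (2R)-2-[(tert-butyldimethylsilyl)oxy]-2-[(2R,6S)-2,6-dimethyloxepan-2-yl]acetyl chloride | ClC(=O)[C@H](O[Si](C)(C)C(C)(C)C)[C@@]1(C)CCC[C@H](C)CO1 | intermediate
12 | (3-methoxy-3-oxopropyl)zinc bromide | COC(=O)CC[Zn]Br | intermediate
13 | methyl (5R)-5-[(tert-butyldimethylsilyl)oxy]-5-[(2R,6S)-2,6-dimethyloxepan-2-yl]-4-oxopentanoate | COC(=O)CCC(=O)[C@H](O[Si](C)(C)C(C)(C)C)[C@@]1(C)CCC[C@H](C)CO1 | intermediate
14 | methyl (3RS,5R)-5-[(tert-butyldimethylsilyl)oxy]-3-[(dimethylamino)methyl]-5-[(2R,6S)-2,6-dimethyloxepan-2-yl]-4-oxopentanoate | COC(=O)CC(CN(C)C)C(=O)[C@H](O[Si](C)(C)C(C)(C)C)[C@@]1(C)CCC[C@H](C)CO1 | intermediate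
15 | N-methyl ammonium iodide of 14 (trimethylammoniomethyl ketone) | COC(=O)CC(C[N+](C)(C)C)C(=O)[C@H](O[Si](C)(C)C(C)(C)C)[C@@]1(C)CCC[C@H](C)CO1.[I-] | intermediate
16 | methyl (5R)-5-[(tert-butyldimethylsilyl)oxy]-5-[(2R,6S)-2,6-dimethyloxepan-2-yl]-3-methylidene-4-oxopentanoate (key-step precursor) | COC(=O)CC(=C)C(=O)[C@H](O[Si](C)(C)C(C)(C)C)[C@@]1(C)CCC[C@H](C)CO1 | intermediate
17 | methyl 2-[(1R,2R,4RS,6R,7S)-2-[(tert-butyldimethylsilyl)oxy]-1,7-dimethyl-3-oxo-11-oxabicyclo[4.4.1]undecan-4-yl]acetate (C7 epimers) | COC(=O)CC1C[C@H]2O[C@](C)(CCC[C@@H]2C)[C@@H](O[Si](C)(C)C(C)(C)C)C1=O | intermediate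
18 | methyl 2-[(1R,2R,4R,6R,7S)-2-[(tert-butyldimethylsilyl)oxy]-1,7-dimethyl-3-oxo-11-oxabicyclo[4.4.1]undecan-4-yl]acetate (key-step product after C7 equilibration) | COC(=O)C[C@H]1C[C@H]2O[C@](C)(CCC[C@@H]2C)[C@@H](O[Si](C)(C)C(C)(C)C)C1=O | intermediate
19 | methyl 2-[(1R,2S,3R,4R,6R,7S)-2-[(tert-butyldimethylsilyl)oxy]-3-hydroxy-1,7-dimethyl-11-oxabicyclo[4.4.1]undecan-4-yl]acetate | COC(=O)C[C@H]1C[C@H]2O[C@](C)(CCC[C@@H]2C)[C@@H](O[Si](C)(C)C(C)(C)C)[C@@H]1O | intermediate
20 | (4S,5R,7R,8R,9S,10R)-9-[(tert-butyldimethylsilyl)oxy]-5,10-epoxygermacran-12,8-olide | C1C(=O)O[C@@H]2[C@@H]1C[C@H]1O[C@](C)(CCC[C@@H]1C)[C@H]2O[Si](C)(C)C(C)(C)C | intermediate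
21 | 11-[(dimethylamino)methyl] derivative of 20 (11RS) | CN(C)CC1C(=O)O[C@@H]2[C@@H]1C[C@H]1O[C@](C)(CCC[C@@H]1C)[C@H]2O[Si](C)(C)C(C)(C)C | intermediate
22 | N-methyl ammonium iodide of 21 | C[N+](C)(C)CC1C(=O)O[C@@H]2[C@@H]1C[C@H]1O[C@](C)(CCC[C@@H]1C)[C@H]2O[Si](C)(C)C(C)(C)C.[I-] | intermediate
23 | (4S,5R,7R,8R,9S,10R)-9-[(tert-butyldimethylsilyl)oxy]-5,10-epoxygermacr-11(13)-en-12,8-olide | C=C1C(=O)O[C@@H]2[C@@H]1C[C@H]1O[C@](C)(CCC[C@@H]1C)[C@H]2O[Si](C)(C)C(C)(C)C | intermediate
24 | (4S,5R,7R,8R,9S,10R)-5,10-epoxy-9-hydroxygermacr-11(13)-en-12,8-olide | C=C1C(=O)O[C@@H]2[C@@H]1C[C@H]1O[C@](C)(CCC[C@@H]1C)[C@H]2O | intermediate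
25 | 3-methylbutanoyl chloride (isovaleryl chloride) | CC(C)CC(Cl)=O | starting material
26 | (4S,5R,7R,8R,9S,10R)-5,10-epoxy-9-(3-methylbutanoyloxy)germacr-11(13)-en-12,8-olide, CNP0274454.1 | C=C1C(=O)O[C@@H]2[C@@H]1C[C@H]1O[C@](C)(CCC[C@@H]1C)[C@H]2OC(=O)CC(C)C | target

## Step count and risks

Total steps: 15. Longest linear sequence: 15 steps (1 to 26); compounds 10 and 25 are commercial and enter directly.

Steps most likely to fail:

1. Step 10 (hydrogen-atom transfer and bridging closure). Hydrogen abstraction may occur at other C–H bonds, and reversible abstraction at the tertiary C4–H would erode C4. The C5 radical may also be quenched by back hydrogen transfer, or add intermolecularly, before the slow 7-endo bridging closure takes place. Fallback with known chemistry, from acid 9 back to 17: esterification of 9 with Me3SiCHN2 (MeOH/PhMe) gives methyl ester F1. The established intermolecular decatungstate-photocatalysed Giese reaction of the ether C5–H bond of F1 with phenyl vinyl sulfone ((Bu4N)4[W10O32], MeCN, 390 nm) gives sulfone F2, with the new chain expected trans to the C4 methyl group. LiN(i-Pr)2 (2.1 equiv, THF, −78 to −20 °C) deprotonates next to sulfur and the carbanion acylates the ester carbon C8 intramolecularly, closing ring B as β-keto sulfone F3; only the C5 epimer with the chain cis to the C10 arm can close. Alkylation of F3 with methyl bromoacetate (K2CO3, acetone) gives alkylated keto sulfone F4. Reductive desulfonylation with aluminium amalgam, Al(Hg), in THF/H2O returns ketone 17, which re-enters at step 11.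

2. Step 4 (oxepane closure). Ionisation at C10 may outrun the slow seven-membered ring closure, leading to hydride shift, elimination to allylic alcohols, partial loss of configuration at C10 or oligomeric ethers. Fallback, from hydroxy acetate 3 (isolated by stopping step 2 before the K2CO3 addition) back to 6, with the roles of nucleophile and electrophile exchanged: TsCl/pyridine gives tosylate acetate F5. K2CO3/MeOH at 0 °C gives allylic alcohol tosylate F6. Sharpless epoxidation as in step 3 gives epoxy tosylate F7. Acid-catalysed hydrolysis (HClO4 cat., THF/H2O) opens the epoxide at the tertiary C10 with inversion to give triol tosylate F8. NaH in dilute THF then closes ring A by intramolecular Williamson etherification of the C10 alkoxide at the primary carbon C5 (7-exo-tet, retention at C10) to give 6.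

3. Step 12 (C8 reduction and lactonisation). Hydride delivery to C8 may show poor facial selectivity, or the silyl group may migrate from O9 to the new C8 alkoxide before the lactone closes. Fallback, from 18 back to 20, replacing steric approach control by hydroxyl-directed delivery: HF (48% aq.)/MeCN gives α-hydroxy ketone F9. Me4N[BH(OAc)3] in AcOH/MeCN at −20 °C binds the C9 hydroxyl and delivers hydride intramolecularly on the exo face (Saksena–Evans reduction, anti-1,2-diol) to give diol ester F10. Pyridinium p-toluenesulfonate in PhMe lactonises this to hydroxy lactone F11. Silylation with t-BuMe2SiOTf/2,6-lutidine returns 20.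

## Further compounds

F1 | step 10 | methyl (2R)-2-[(tert-butyldimethylsilyl)oxy]-2-[(2R,6S)-2,6-dimethyloxepan-2-yl]acetate | COC(=O)[C@H](O[Si](C)(C)C(C)(C)C)[C@@]1(C)CCC[C@H](C)CO1
F2 | step 10 | methyl (2R)-2-[(tert-butyldimethylsilyl)oxy]-2-[(2R,6S,7R)-2,6-dimethyl-7-[2-(phenylsulfonyl)ethyl]oxepan-2-yl]acetate | COC(=O)[C@H](O[Si](C)(C)C(C)(C)C)[C@@]1(C)CCC[C@H](C)[C@@H](CCS(=O)(=O)c2ccccc2)O1
F3 | step 10 | (1R,2R,4RS,6R,7S)-2-[(tert-butyldimethylsilyl)oxy]-1,7-dimethyl-4-(phenylsulfonyl)-11-oxabicyclo[4.4.1]undecan-3-one | O=S(=O)(c1ccccc1)C1C[C@H]2O[C@](C)(CCC[C@@H]2C)[C@@H](O[Si](C)(C)C(C)(C)C)C1=O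
F4 | step 10 | methyl 2-[(1R,2R,4RS,6R,7S)-2-[(tert-butyldimethylsilyl)oxy]-1,7-dimethyl-3-oxo-4-(phenylsulfonyl)-11-oxabicyclo[4.4.1]undecan-4-yl]acetate | COC(=O)CC1(S(=O)(=O)c2ccccc2)C[C@H]2O[C@](C)(CCC[C@@H]2C)[C@@H](O[Si](C)(C)C(C)(C)C)C1=O
F5 | step 4 | (2E,7S)-3,7-dimethyl-8-[(4-methylbenzenesulfonyl)oxy]oct-2-en-1-yl acetate | Cc1ccc(cc1)S(=O)(=O)OC[C@@H](C)CCC/C(C)=C/COC(C)=O
F6 | step 4 | (2S,6E)-8-hydroxy-2,6-dimethyloct-6-en-1-yl 4-methylbenzenesulfonate | Cc1ccc(cc1)S(=O)(=O)OC[C@@H](C)CCC/C(C)=C/CO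
F7 | step 4 | (2S)-5-[(2S,3S)-3-(hydroxymethyl)-2-methyloxiran-2-yl]-2-methylpentyl 4-methylbenzenesulfonate | Cc1ccc(cc1)S(=O)(=O)OC[C@@H](C)CCC[C@]1(C)O[C@H]1CO
F8 | step 4 | (2S,6R,7S)-6,7,8-trihydroxy-2,6-dimethyloctyl 4-methylbenzenesulfonate | Cc1ccc(cc1)S(=O)(=O)OC[C@@H](C)CCC[C@@](C)(O)[C@@H](O)CO
F9 | step 12 | methyl 2-[(1R,2R,4R,6R,7S)-2-hydroxy-1,7-dimethyl-3-oxo-11-oxabicyclo[4.4.1]undecan-4-yl]acetate | COC(=O)C[C@H]1C[C@H]2O[C@](C)(CCC[C@@H]2C)[C@@H](O)C1=O
F10 | step 12 | methyl 2-[(1R,2S,3R,4R,6R,7S)-2,3-dihydroxy-1,7-dimethyl-11-oxabicyclo[4.4.1]undecan-4-yl]acetate | COC(=O)C[C@H]1C[C@H]2O[C@](C)(CCC[C@@H]2C)[C@@H](O)[C@@H]1O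
F11 | step 12 | (4S,5R,7R,8R,9S,10R)-5,10-epoxy-9-hydroxygermacran-12,8-olide | C1C(=O)O[C@@H]2[C@@H]1C[C@H]1O[C@](C)(CCC[C@@H]1C)[C@H]2O
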